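At 144 h, the time asked about, the south flask read 42.7%, and it had already read 42.2% at 12.0 h.

| flask | free monomer | initiator | temperature | remark | time |
|---|---|---|---|---|---|
| south | 0.033 M | 2.5 mol% | 60 °C | the very flask that is asked about, followed so far |  |
| north-east | 0.033 M | 5 mol% | 55 °C | run made earlier |  |
| flask | 0.033 M | 2.5 mol% | 60 °C |  | 6.0 d |

- south (time / h: monomer in chains / %): 12.0: 42.2; 20.0: 42.6; 40.0: 42.8; 72.0: 42.6; 144: 42.7
- north-east (time / h: monomer in chains / %): 1.50: 52.6; 3.00: 54.8; 5.00: 54.1; 6.00: 53.6; 8.00: 55.2

(scatter of a reading: 0.5 percentage points)

- Sunday's: at 6.0 d raise the temperature by 25 K, then wait 3.0 d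
- Monday's: at 6.0 d add initiator, 50.0% of the amount charged, then wait 3.0 d
- Saturday's: at 6.0 d take out 90% of the monomer in chains then present, then wait 3.0 d
- Friday's: change nothing and wait 3.0 d more

* monomer in chains, in percent of the free monomer first charged, at 6.0 d
* the option that brings most further monomer in chains ("none" if no option brings more than 2 percentage points) (Sunday's / Monday's / Saturday's / Friday's / none)
* monomer in chains present, with what was taken out counted in, in percent of the free monomer first charged, after Sunday's
* monomer in chains present, with what was taken out counted in, in percent of the free monomer first charged, after Saturday's

- monomer in chains that was removed still counts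
- the numbers in the tables scatter with a standard deviation of 0.5 percentage points
- additions bring no volume worth counting

The widest gap between the south readings was 0.6 percentage points, against a scatter of 0.5 points. So I saw no drift and took their mean, 42.6%, as my answer for now.

That left 0.0189 M of free monomer in the south flask. I read this as the rest level, the free monomer at which chains gain and lose monomer at equal pace. The usual term is equilibrium monomer concentration.

The north-east flask levelled at 54.4% from 3.00 h on. Its level, 0.0150 M, was lower than the south one. If the temperature alone did this, the step from 55 °C to 60 °C multiplied the level by 1.26.

Repeating that step over Sunday's rise gave 0.0602 M, more than the 0.033 M charged. So I expected Sunday's to empty the chains, leaving g1 near zero. On my reading, Saturday's leaves free monomer at the rest level, so g3 stays at 42.6%. On the same reading, waiting and added initiator leave that level where it stands, so I chose none.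

The weak link was that factor, because the north-east flask also held twice the initiator. So I reckoned what Sunday's needs: the level must grow by a factor of 1.74 to reach the 0.033 M charged. My repeated step gave a factor of 3.19, which is larger, so I kept my estimate for Sunday's.

The forecast gave 42.7%, none, 4% and 42.7%, on “a fixed free-monomer level set mainly by temperature”. It differed from me on g1, which I put near zero.

The south flask gave 42.9%, none, 0.0165% and 43.0%.

    monomer in chains + living end → free monomer + living end, rate k1*[living end] as long as [monomer in chains] is above zero (k = 0.660 min⁻¹, Ea = 89.0 kJ mol⁻¹)
    free monomer + initiator → living end + monomer in chains (k = 4.30 M⁻¹ min⁻¹, Ea = 75.0 kJ mol⁻¹)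
    free monomer + living end → monomer in chains + living end, rate k3*[living end]*[free monomer] (k = 35.0 M⁻¹ min⁻¹, Ea = 48.0 kJ mol⁻¹)
    (constants at 60 °C)

The forecast was right, but the answer for now had moved by 5 points at 0.0304 M or 0.0362 M of free monomer. The rest level gave 77.2% for a neighbour charged with 0.083 M, which simulated 77.3%. Another neighbour, charged with 0.0083 M, below the rest level, simulated 0.0312%. The south flask had come to rest: at 144 h monomer in chains was made 1.00 times as fast as it was used up, each step taken net. Left ten times as long, to 1440 h, it changed by nothing and stood at 42.9%.

(The runs are calculated with constants of no real substance.)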